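## Structural features

The target 31 is a dimeric isoflavan in which two chromans are joined through a central benzene ring. Chroman P (O1, C2, C3, C4, C4a to C8a, benzo ring A with the C7 hydroxyl) carries ring B, a 3-hydroxy-2,4-dimethoxyphenyl group, on C3 and ring E on C4. Ring E (C2' hydroxyl, C4' methoxy) is bound through C5' to C4 and through C1' to C3q of chroman Q, a 7-hydroxy-3-arylchroman. C3 (R) and C4 (S) are adjacent and hold ring B and ring E trans. C3q (R) stands alone, five bonds from C4 across the meta positions of ring E, so only a reagent can set it. The fragile groups are four free phenols on electron-rich rings and the doubly benzylic C4–H, which lies para to the C2' hydroxyl and can be lost through a quinone methide. Three methyl ethers must also stay distinct from four hydroxyls. The real difficulty is C4, a diarylmethine that bears a tetrasubstituted arene flanked by a methoxy group and must be trans to the aryl group on C3. The key step uses the para relationship between the C2' hydroxyl and C5': oxidation of the ring E phenol makes the C4 methylene an electrophile, and C4a of ring A (ortho to O1, para to the C7 oxygen) sits six atoms away as the nucleophile.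

## Logic of the disconnections

**31 from 30.** The four benzyl–oxygen bonds are cut. One hydrogenolysis frees all four phenols at the end, so every earlier step handles ethers only and the methyl ethers are never touched. The forward step must meet no other cleavable bond: O1–C2 and O1q–C2q are not benzylic and C4 bears no leaving group.

**30 from 29.** The C3q–H and C4q–H bonds are cut, making C3q sp2. C3q is too far from C3 and C4 for substrate control, and a trisubstituted cyclic styrene is a standard substrate for iridium P,N catalysts. The gain is one stereocentre less and a flat fragment that can be attached by cross-coupling. The demand is face selection by the ligand alone, without loss of benzyl ethers.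

**29 from 28 and 27.** The C1'–C3q bond between two sp2 carbons is cut. It is the only bond linking the halves, and 28 already carries bromine on C1'. The molecule falls into the chroman P/ring E block and a small achiral chromene. The demand is oxidative addition at an electron-rich aryl bromide flanked by a benzyloxy group.

**27 from 22 through 26, 25, 24 and 23.** C3q–B is cut back to C3q–Br, the double bond to a bromohydrin, then to the α-bromo ketone and the ketone, and last the benzyl–oxygen bond. Dehydration of 25 fixes bromine on C3q without ambiguity, because the cation forms at C4q. The demand is α-bromination that spares the activated benzo ring.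

**28 from 21.** The benzyl–oxygen bond on the C2' oxygen is cut. The free phenol is needed in the key step but harmful afterwards. The demand is a simple alkylation of an ortho-bromophenol.

**21 from 19 via 20.** The C4–C4a bond is cut, which opens the pyran ring of chroman P and removes the C4 stereocentre. The cut is placed here because C4 is para-benzylic to the C2' hydroxyl and C4a is the matching nucleophile. The gain is an open-chain ether with one stereocentre and a bare C4 methylene. The demands are oxidation of the phenol only, attack by the ring A carbon para to the benzyloxy group, addition trans to ring B, and a stop after two electrons. In 19 the only free hydroxyl is on ring E; rings A and B carry benzyl ethers, and bromine on C1' blocks the open ortho position.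

**19 from 18.** The S–O bond of a sulfonate is cut. Through steps 9 to 12 the ring E oxygen needs a group that is electron-withdrawing, so that 13 does not ionise as a 2,4-dioxygenated benzyl bromide would. It must also resist amide base, hydride and Mitsunobu reagents and come off beside benzyl ethers and the aryl bromide. The demand is S–O cleavage without alkylation of the phenoxide.

**18 from 16 and 17.** The C2–O1 bond is cut. An alkyl aryl ether from a primary alcohol and a phenol brings in ring A whole, with its benzyloxy group in place. The demand is that 17 is the only phenolic nucleophile present.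

**16 from 15.** C2 is taken back to the acyl level with the auxiliary attached. A carbonyl next to C3 allows enolate chemistry. The demand is reduction without epimerisation at C3 or opening of the oxazolidinone ring.

**15 from 8 and 13 via 14.** The C3–C4 bond is cut. This puts the new stereocentre α to the imide, where the auxiliary controls the face, and leaves C4 as the unfunctionalised methylene. Two arene blocks of similar size result. The demands are a reactive but non-ionising benzyl bromide and a quench that does not epimerise the α-aryl centre.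

**13 from 9 through 12, 11 and 10.** The benzylic C–Br, the alcohol C–H, the O–S and the C1'–Br bonds are cut in turn. The substituents of 9 all direct bromine to C1'. The demand is clean mono-bromination.

**8 from 5 and 6 via 7; 5 from 1 through 4, 3 and 2.** The N–acyl bond is cut, then the C1''–CH2 bond (aryl bromide plus an acetate enolate equivalent), then C1''–Br and the benzyl–oxygen bond. In 2 the only activated free position is the one needed for C1''. The demand is enolate arylation at an ortho-methoxy bromide.

## Other disconnections considered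

**Alternative 1:** The cut is at C4–C4a and at the C3–ring B bond, both in one operation.
- **Forward step.** Alkenyl boronate A2 and aryllithium A3 give a boron ate complex. The arylpalladium species from triflate A4 (Pd(OAc)2 as divalent palladium source, chiral bisphosphine) makes ring B migrate from boron to C3 anti to palladium, and reductive elimination joins C4 to ring A to give boronate A1.
- **In favour.** Both centres of chroman P are set by a catalyst in one convergent step, no auxiliary is used, and no electron-rich phenol has to be oxidised.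
- **Against.** β-Aryl alkenyl boronates are the sluggish class for this metallate shift, and A3 and A4 are both ortho-substituted. A2 must already contain chroman Q, so the most valuable fragment runs through the least certain step. The boron on C3 then has to be exchanged for the C2 methylene by Matteson homologation at a hindered secondary benzylic boronate, followed by oxidation, acetal removal and ring closure.
- **Comparison.** On structure it forms two bonds and two stereocentres against one bond and one stereocentre, but closes no ring. On mechanism it is catalyst control against substrate control. On step economy it needs about five steps after the coupling against four here, with chroman Q built first. It is the better plan on stereochemical economy and on avoiding oxidation; it is equal on the final deprotection.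

**Alternative 2:** The cut is at C3q–C1' and at the bond from C4q to the C2' oxygen.
- **Forward step.** Chromene A6 adds to quinone A7 bound to the chiral titanium TADDOLate made from TiCl2(OiPr)2 (tetravalent titanium). The benzylic cation at C4q is captured by the quinone oxygen, and tautomerisation gives pterocarpan A5.
- **In favour.** The ring E–chroman Q unit and C3q arise in one step from two simple compounds. The oxygen bridge protects the C2' oxygen and would open by hydrogenolysis of the benzylic C4q–O bond in the final debenzylation.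
- **Against.** The chiral titanium reagent is stoichiometric, and cyclobutane formation competes. C5' emerges as a hydroxyl, so the bond to C4 needs sulfonylation and a cross-coupling. The trans C3/C4 pair of chroman P, the hardest element, is not addressed at all. The anodic step could not follow directly, because the C2' oxygen is tied up in the furan ring.
- **Comparison.** For the chroman Q half it is the better plan on step count (one step against steps 15 to 22) and equal in being reagent-controlled. For the whole molecule it is weaker, because a second key step for chroman P would still be needed.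

**Alternative 3:** The cut is at C1'–C6' and C4'–C5', so ring E itself is built.
- **Forward step.** Diene A9 and ynone A10 undergo Diels–Alder addition. Loss of methanol and of the silyl group aromatises the adduct to benzophenone A8.
- **In favour.** The polarity of the cycloaddition fixes the full substitution pattern of ring E, with no bromination or blocking group. The two halves are joined convergently and the C2' hydroxyl arrives free.
- **Against.** C4 is a ketone that carries neither C3, ring B nor C2. A three-carbon unit must be added to a hindered diaryl ketone and two stereocentres set afterwards. A9 needs a multistep synthesis from an enantioenriched chroman Q unit and is moisture-sensitive.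
- **Comparison.** It is the better plan on arene regiochemistry and equal on convergence and on closing one ring. It is weaker on mechanism, since the step sets no stereocentre, and on step economy, since the whole pyran ring of chroman P remains to be made.

Key step: step 14

**Remarks on the chemistry**
- Configurations were re-derived from the target: C3 is R in 15 to 21 and 28 to 31, C4 is S (trans), C3q is R. Compounds 19 and 21 agree with this and needed no correction.
- The ring E oxygen is carried as a tosylate up to step 13, for the reasons stated under 19 from 18.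
- Chroman Q is entered from commercial 7-hydroxychroman-4-one (22), because dehydration of 25 places bromine on C3q unambiguously.
- The (S)-ligand is written for step 22 on the assumption that it delivers hydrogen to the Si face of C3q; if the sense of induction on this substrate class is the opposite, the (R)-ligand is used.

## Route

Step 1
Reactants: 1 2,6-dimethoxyphenol
Product: 2 2-(benzyloxy)-1,3-dimethoxybenzene
Conditions: BnBr, K2CO3, DMF, 60 °C
Reagents that add atoms: benzyl bromide, BrCc1ccccc1
Why: Williamson etherification; the benzyl group leaves with the others in step 23 and, unlike the free phenol, does not direct the next substitution para to this oxygen.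

Step 2
Reactants: 2 2-(benzyloxy)-1,3-dimethoxybenzene
Product: 3 3-(benzyloxy)-1-bromo-2,4-dimethoxybenzene
Conditions: NBS, MeCN, 0 °C to rt
Reagents that add atoms: N-bromosuccinimide, O=C1CCC(=O)N1Br
Why: Electrophilic aromatic bromination; the central alkoxy group is twisted out of conjugation, so attack goes ortho and para to the flanking methoxy groups, which is the carbon needed as C1'' of ring B.

Step 3
Reactants: 3 3-(benzyloxy)-1-bromo-2,4-dimethoxybenzene
Product: 4 tert-butyl 2-[3-(benzyloxy)-2,4-dimethoxyphenyl]acetate
Conditions: BrZnCH2CO2tBu, Pd(dba)2 (cat.), P(t-Bu)3 (cat.), THF, rt to 60 °C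
Reagents that add atoms: (2-tert-butoxy-2-oxoethyl)zinc bromide, CC(C)(C)OC(=O)C[Zn]Br
Why: Palladium-catalysed α-arylation of an ester zinc enolate (Negishi-type coupling of a Reformatsky reagent); the neutral zinc enolate needs no strong base and tolerates the benzyl ether.

Step 4
Reactants: 4 tert-butyl 2-[3-(benzyloxy)-2,4-dimethoxyphenyl]acetate
Product: 5 2-[3-(benzyloxy)-2,4-dimethoxyphenyl]acetic acid
Conditions: CF3CO2H/CH2Cl2 1:4, 0 °C to rt
Reagents that add atoms: none
Why: Acidolysis of the tert-butyl ester with loss of isobutene; aryl benzyl and methyl ethers are stable to trifluoroacetic acid at this temperature.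

Step 5
Reactants: 5 2-[3-(benzyloxy)-2,4-dimethoxyphenyl]acetic acid, 6 (R)-4-benzyl-1,3-oxazolidin-2-one
Product: 8 (R)-4-benzyl-3-{2-[3-(benzyloxy)-2,4-dimethoxyphenyl]acetyl}-1,3-oxazolidin-2-one, via mixed pivalic anhydride 7 (not isolated)
Conditions: t-BuCOCl, Et3N, THF, −20 °C; then 6, LiCl, −20 °C to rt
Reagents that add atoms: none
Why: N-acylation of the oxazolidinone through a mixed anhydride, which is attacked at the less hindered arylacetyl carbonyl; LiCl and Et3N make the auxiliary nucleophilic enough without butyllithium.

Step 6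
Reactants: 9 4-hydroxy-2-methoxybenzaldehyde
Product: 10 5-bromo-4-hydroxy-2-methoxybenzaldehyde
Conditions: Br2, AcOH, 15 °C
Reagents that add atoms: bromine, BrBr
Why: Electrophilic aromatic bromination ortho to the hydroxyl and para to the methoxy group; the position between the two oxygens is hindered and the aldehyde also directs to this carbon, the future C1'.

Step 7
Reactants: 10 5-bromo-4-hydroxy-2-methoxybenzaldehyde
Product: 11 2-bromo-4-formyl-5-methoxyphenyl 4-methylbenzenesulfonate
Conditions: TsCl, Et3N, DMAP (cat.), CH2Cl2, 0 °C to rt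
Reagents that add atoms: 4-methylbenzenesulfonyl chloride, Cc1ccc(S(=O)(=O)Cl)cc1
Why: O-sulfonylation of the phenol; the electron-poor sulfonate stabilises the later benzyl bromide, resists base, hydride and Mitsunobu reagents and is orthogonal to benzyl ethers.

Step 8
Reactants: 11 2-bromo-4-formyl-5-methoxyphenyl 4-methylbenzenesulfonate
Product: 12 2-bromo-4-(hydroxymethyl)-5-methoxyphenyl 4-methylbenzenesulfonate
Conditions: NaBH4, THF/MeOH, 0 °C
Reagents that add atoms: none
Why: Hydride reduction of the aldehyde; aryl sulfonate and aryl bromide are inert to NaBH4.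

Step 9
Reactants: 12 2-bromo-4-(hydroxymethyl)-5-methoxyphenyl 4-methylbenzenesulfonate
Product: 13 2-bromo-4-(bromomethyl)-5-methoxyphenyl 4-methylbenzenesulfonate
Conditions: PBr3, CH2Cl2, 0 °C
Reagents that add atoms: phosphorus tribromide, BrP(Br)Br
Why: Substitution of the benzylic alcohol through its phosphite ester (SN2); with the para oxygen sulfonylated the bromide does not ionise and can be stored.

Step 10
Reactants: 8 (R)-4-benzyl-3-{2-[3-(benzyloxy)-2,4-dimethoxyphenyl]acetyl}-1,3-oxazolidin-2-one, 13 2-bromo-4-(bromomethyl)-5-methoxyphenyl 4-methylbenzenesulfonate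
Product: 15 2-bromo-5-methoxy-4-{(2R)-2-[3-(benzyloxy)-2,4-dimethoxyphenyl]-3-[(4R)-4-benzyl-2-oxo-1,3-oxazolidin-3-yl]-3-oxopropyl}phenyl 4-methylbenzenesulfonate, via sodium enolate 14 (not isolated)
Conditions: NaN(SiMe3)2, THF, −78 °C; then 13, −78 to −40 °C; AcOH quench at −78 °C
Reagents that add atoms: none
Why: Evans auxiliary alkylation: the chelated (Z)-enolate 14 is shielded on the face of the auxiliary benzyl group, so 13 enters from the other face and C3 is formed R (the R auxiliary is required because ring B outranks the new methylene). The cold buffered quench avoids epimerisation of the acidic α-aryl centre.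

Step 11
Reactants: 15 2-bromo-5-methoxy-4-{(2R)-2-[3-(benzyloxy)-2,4-dimethoxyphenyl]-3-[(4R)-4-benzyl-2-oxo-1,3-oxazolidin-3-yl]-3-oxopropyl}phenyl 4-methylbenzenesulfonate
Product: 16 2-bromo-4-{(2R)-2-[3-(benzyloxy)-2,4-dimethoxyphenyl]-3-hydroxypropyl}-5-methoxyphenyl 4-methylbenzenesulfonate
Conditions: LiBH4, H2O (1 equiv), Et2O/THF, 0 °C
Reagents that add atoms: none
Why: Reductive cleavage of the N-acyloxazolidinone at the exocyclic carbonyl gives the primary alcohol without touching C3, the sulfonate or the aryl bromide; 6 is recovered.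

Step 12
Reactants: 16 2-bromo-4-{(2R)-2-[3-(benzyloxy)-2,4-dimethoxyphenyl]-3-hydroxypropyl}-5-methoxyphenyl 4-methylbenzenesulfonate, 17 3-(benzyloxy)phenol
Product: 18 2-bromo-4-{(2R)-2-[3-(benzyloxy)-2,4-dimethoxyphenyl]-3-[3-(benzyloxy)phenoxy]propyl}-5-methoxyphenyl 4-methylbenzenesulfonate
Conditions: PPh3, DIAD, THF, 0 °C to rt
Reagents that add atoms: none
Why: Mitsunobu etherification of the primary alcohol with the phenol forms C2–O1; C3 is not involved, and 17 is the only phenolic nucleophile because the ring E oxygen is masked.

Step 13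
Reactants: 18 2-bromo-4-{(2R)-2-[3-(benzyloxy)-2,4-dimethoxyphenyl]-3-[3-(benzyloxy)phenoxy]propyl}-5-methoxyphenyl 4-methylbenzenesulfonate
Product: 19 2-bromo-4-{(2R)-2-[3-(benzyloxy)-2,4-dimethoxyphenyl]-3-[3-(benzyloxy)phenoxy]propyl}-5-methoxyphenol
Conditions: KOH, 1,4-dioxane/H2O 4:1, 80 °C; then 1 M HCl
Reagents that add atoms: none
Why: Hydroxide attacks sulfur of the aryl sulfonate (S–O cleavage) and frees the ring E phenol; the alcohol-free medium prevents O-alkylation of the phenoxide by a sulfonate ester, and ethers and aryl bromide are inert.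

Step 14
Reactants: 19 2-bromo-4-{(2R)-2-[3-(benzyloxy)-2,4-dimethoxyphenyl]-3-[3-(benzyloxy)phenoxy]propyl}-5-methoxyphenol
Product: 21 2-bromo-4-{(3R,4S)-7-(benzyloxy)-3-[3-(benzyloxy)-2,4-dimethoxyphenyl]-3,4-dihydro-2H-chromen-4-yl}-5-methoxyphenol, via para-quinone methide 20 (not isolated)
Conditions: graphite anode, Pt cathode, undivided cell, constant current (2 mA cm−2), 2.1 F mol−1, n-Bu4NPF6 (0.1 M), 2,6-lutidine (1 equiv), (CF3)2CHOH/CH2Cl2 9:1, 5 mM, 0 °C
Reagents that add atoms: none
Why: Proposed new method: at the anode the phenol of 19 loses two electrons and two protons (the second from C4) to give para-quinone methide 20, which hexafluoroisopropanol activates by hydrogen bonding without adding irreversibly; the closest known reaction type is oxidation of 4-alkylphenols (anodic, Ag2O or DDQ) to para-quinone methides that electron-rich arenes trap in a Friedel–Crafts alkylation, here made intramolecular. The ring A carbon ortho to O1 and para to the benzyloxy group attacks C4, the arenium ion loses a proton and ring E returns to the phenol, while the cathode reduces the released protons to hydrogen. The pyran ring closes in a 6-exo-trig mode with respect to the C4=C5' bond. C4 is controlled by C3: allylic strain holds C3–H in the plane of the methide, so the aryloxymethyl arm and ring B lie on opposite faces and ring A arrives through a chair-like transition state that leaves ring B and ring E both equatorial, that is trans (3R,4S). Chemoselectivity rests on the phenol–lutidine couple being oxidised below the potential of the benzyl aryl ethers of rings A and B. Regioselectivity rests on the hindered position between the two oxygens of ring A, and bromine on C1' blocks ortho coupling of the phenoxyl radical. Over-oxidation of 21 is limited by the charge passed and because a methide at the now fully substituted C4 would clash with the C4' methoxy group.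

Step 15
Reactants: 22 7-hydroxychroman-4-one
Product: 23 7-(benzyloxy)chroman-4-one
Conditions: BnBr, K2CO3, acetone, reflux
Reagents that add atoms: benzyl bromide, BrCc1ccccc1
Why: Williamson etherification of the phenol; K2CO3 is too weak to open the chromanone ring by β-elimination.

Step 16
Reactants: 23 7-(benzyloxy)chroman-4-one
Product: 24 7-(benzyloxy)-3-bromochroman-4-one
Conditions: CuBr2, EtOAc/CHCl3 1:1, reflux
Reagents that add atoms: copper dibromide, Br[Cu]Br
Why: α-Bromination of the ketone through its enol with CuBr2 (divalent copper), which leaves the activated benzo ring alone where Br2 might not.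

Step 17
Reactants: 24 7-(benzyloxy)-3-bromochroman-4-one
Product: 25 7-(benzyloxy)-3-bromochroman-4-ol
Conditions: NaBH4, THF/MeOH, 0 °C
Reagents that add atoms: none
Why: Hydride reduction of the α-bromo ketone to the bromohydrin; the configuration at both carbons is irrelevant because both become sp2 in step 18.

Step 18
Reactants: 25 7-(benzyloxy)-3-bromochroman-4-ol
Product: 26 7-(benzyloxy)-3-bromo-2H-chromene
Conditions: TsOH·H2O (cat.), toluene, reflux, Dean–Stark
Reagents that add atoms: none
Why: Acid-catalysed E1 dehydration through the C4q cation, stabilised by O1q and the para benzyloxy group; the proton is lost from C3q, so bromine ends on the styrenic double bond.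

Step 19
Reactants: 26 7-(benzyloxy)-3-bromo-2H-chromene
Product: 27 2-[7-(benzyloxy)-2H-chromen-3-yl]-4,4,5,5-tetramethyl-1,3,2-dioxaborolane
Conditions: B2pin2, PdCl2(dppf) (cat.), KOAc, 1,4-dioxane, 80 °C
Reagents that add atoms: bis(pinacolato)diboron, CC1(C)OB(OC1(C)C)B1OC(C)(C)C(C)(C)O1
Why: Miyaura borylation of the alkenyl bromide (oxidative addition, acetate-assisted transmetalation, reductive elimination).

Step 20
Reactants: 21 2-bromo-4-{(3R,4S)-7-(benzyloxy)-3-[3-(benzyloxy)-2,4-dimethoxyphenyl]-3,4-dihydro-2H-chromen-4-yl}-5-methoxyphenol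
Product: 28 (3R,4S)-7-(benzyloxy)-4-[4-(benzyloxy)-5-bromo-2-methoxyphenyl]-3-[3-(benzyloxy)-2,4-dimethoxyphenyl]chromane
Conditions: BnBr, K2CO3, DMF, rt
Reagents that add atoms: benzyl bromide, BrCc1ccccc1
Why: Williamson etherification; capping the ring E phenol removes the para-quinone methide pathway at C4 and prevents acid-induced addition of the ortho hydroxyl to the chromene in steps 21 and 22.

Step 21
Reactants: 28 (3R,4S)-7-(benzyloxy)-4-[4-(benzyloxy)-5-bromo-2-methoxyphenyl]-3-[3-(benzyloxy)-2,4-dimethoxyphenyl]chromane, 27 2-[7-(benzyloxy)-2H-chromen-3-yl]-4,4,5,5-tetramethyl-1,3,2-dioxaborolane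
Product: 29 (3R,4S)-7-(benzyloxy)-4-{4-(benzyloxy)-5-[7-(benzyloxy)-2H-chromen-3-yl]-2-methoxyphenyl}-3-[3-(benzyloxy)-2,4-dimethoxyphenyl]chromane
Conditions: Pd(OAc)2 (cat.), SPhos, K3PO4, toluene/H2O 10:1, 80 °C
Reagents that add atoms: none
Why: Suzuki–Miyaura coupling forms C1'–C3q; the bulky electron-rich biarylphosphine promotes oxidative addition at the hindered, electron-rich C1'–Br bond.

Step 22
Reactants: 29 (3R,4S)-7-(benzyloxy)-4-{4-(benzyloxy)-5-[7-(benzyloxy)-2H-chromen-3-yl]-2-methoxyphenyl}-3-[3-(benzyloxy)-2,4-dimethoxyphenyl]chromane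
Product: 30 (3R,4S)-7-(benzyloxy)-4-{4-(benzyloxy)-5-[(3R)-7-(benzyloxy)chroman-3-yl]-2-methoxyphenyl}-3-[3-(benzyloxy)-2,4-dimethoxyphenyl]chromane
Conditions: H2 (50 bar), [Ir(cod)((S)-tBu-PHOX)]B[3,5-(CF3)2C6H3]4 (2 mol%), CH2Cl2, rt
Reagents that add atoms: none
Why: Iridium-catalysed asymmetric hydrogenation of a trisubstituted styrenic olefin with a chiral P,N ligand; C3 and C4 are remote, so the ligand alone selects the Si face of C3q and gives 3R. Benzyl ethers are not cleaved by this catalyst.

Step 23
Reactants: 30 (3R,4S)-7-(benzyloxy)-4-{4-(benzyloxy)-5-[(3R)-7-(benzyloxy)chroman-3-yl]-2-methoxyphenyl}-3-[3-(benzyloxy)-2,4-dimethoxyphenyl]chromane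
Product: 31 (3R,4S)-4-{4-hydroxy-5-[(3R)-7-hydroxychroman-3-yl]-2-methoxyphenyl}-3-(3-hydroxy-2,4-dimethoxyphenyl)chroman-7-ol
Conditions: H2 (1 atm), Pd/C (10%), EtOAc/MeOH 1:1, rt
Reagents that add atoms: none
Why: Hydrogenolysis of the four benzyl aryl ethers; the chroman O–CH2 bonds are not benzylic and C4 bears no leaving group, so the skeleton and the three stereocentres are untouched.

## Compound list

1 | 2,6-dimethoxyphenol | COc1cccc(OC)c1O | starting material
2 | 2-(benzyloxy)-1,3-dimethoxybenzene | COc1cccc(OC)c1OCc1ccccc1 | intermediate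
3 | 3-(benzyloxy)-1-bromo-2,4-dimethoxybenzene | COc1ccc(Br)c(OC)c1OCc1ccccc1 | intermediate
4 | tert-butyl 2-[3-(benzyloxy)-2,4-dimethoxyphenyl]acetate | COc1ccc(CC(=O)OC(C)(C)C)c(OC)c1OCc1ccccc1 | intermediate
5 | 2-[3-(benzyloxy)-2,4-dimethoxyphenyl]acetic acid | COc1ccc(CC(=O)O)c(OC)c1OCc1ccccc1 | intermediate
6 | (R)-4-benzyl-1,3-oxazolidin-2-one | O=C1N[C@H](Cc2ccccc2)CO1 | starting material
7 | 2-[3-(benzyloxy)-2,4-dimethoxyphenyl]acetic pivalic anhydride (not isolated) | COc1ccc(CC(=O)OC(=O)C(C)(C)C)c(OC)c1OCc1ccccc1 | intermediate
8 | (R)-4-benzyl-3-{2-[3-(benzyloxy)-2,4-dimethoxyphenyl]acetyl}-1,3-oxazolidin-2-one | COc1ccc(CC(=O)N2C(=O)OC[C@H]2Cc2ccccc2)c(OC)c1OCc1ccccc1 | intermediate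
9 | 4-hydroxy-2-methoxybenzaldehyde | COc1cc(O)ccc1C=O | starting material
10 | 5-bromo-4-hydroxy-2-methoxybenzaldehyde | COc1cc(O)c(Br)cc1C=O | intermediate
11 | 2-bromo-4-formyl-5-methoxyphenyl 4-methylbenzenesulfonate | COc1cc(OS(=O)(=O)c2ccc(C)cc2)c(Br)cc1C=O | intermediate
12 | 2-bromo-4-(hydroxymethyl)-5-methoxyphenyl 4-methylbenzenesulfonate | COc1cc(OS(=O)(=O)c2ccc(C)cc2)c(Br)cc1CO | intermediate
13 | 2-bromo-4-(bromomethyl)-5-methoxyphenyl 4-methylbenzenesulfonate | COc1cc(OS(=O)(=O)c2ccc(C)cc2)c(Br)cc1CBr | intermediate
14 | sodium (Z)-enolate of 8 (not isolated) | [Na+].[O-]/C(=C\c1ccc(OC)c(OCc2ccccc2)c1OC)N1C(=O)OC[C@H]1Cc1ccccc1 | intermediate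
15 | 2-bromo-5-methoxy-4-{(2R)-2-[3-(benzyloxy)-2,4-dimethoxyphenyl]-3-[(4R)-4-benzyl-2-oxo-1,3-oxazolidin-3-yl]-3-oxopropyl}phenyl 4-methylbenzenesulfonate | COc1cc(OS(=O)(=O)c2ccc(C)cc2)c(Br)cc1C[C@@H](C(=O)N1C(=O)OC[C@H]1Cc1ccccc1)c1ccc(OC)c(OCc2ccccc2)c1OC | intermediate
16 | 2-bromo-4-{(2R)-2-[3-(benzyloxy)-2,4-dimethoxyphenyl]-3-hydroxypropyl}-5-methoxyphenyl 4-methylbenzenesulfonate | COc1cc(OS(=O)(=O)c2ccc(C)cc2)c(Br)cc1C[C@@H](CO)c1ccc(OC)c(OCc2ccccc2)c1OC | intermediate
17 | 3-(benzyloxy)phenol | Oc1cccc(OCc2ccccc2)c1 | starting material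
18 | 2-bromo-4-{(2R)-2-[3-(benzyloxy)-2,4-dimethoxyphenyl]-3-[3-(benzyloxy)phenoxy]propyl}-5-methoxyphenyl 4-methylbenzenesulfonate | COc1cc(OS(=O)(=O)c2ccc(C)cc2)c(Br)cc1C[C@@H](COc1cccc(OCc2ccccc2)c1)c1ccc(OC)c(OCc2ccccc2)c1OC | intermediate
19 | 2-bromo-4-{(2R)-2-[3-(benzyloxy)-2,4-dimethoxyphenyl]-3-[3-(benzyloxy)phenoxy]propyl}-5-methoxyphenol | COc1cc(O)c(Br)cc1C[C@@H](COc1cccc(OCc2ccccc2)c1)c1ccc(OC)c(OCc2ccccc2)c1OC | intermediate
20 | 4-{(2R)-2-[3-(benzyloxy)-2,4-dimethoxyphenyl]-3-[3-(benzyloxy)phenoxy]propylidene}-2-bromo-5-methoxycyclohexa-2,5-dien-1-one (not isolated) | COC1=CC(=O)C(Br)=C/C1=C\[C@@H](COc1cccc(OCc2ccccc2)c1)c1ccc(OC)c(OCc2ccccc2)c1OC | intermediate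
21 | 2-bromo-4-{(3R,4S)-7-(benzyloxy)-3-[3-(benzyloxy)-2,4-dimethoxyphenyl]-3,4-dihydro-2H-chromen-4-yl}-5-methoxyphenol (trans) | COc1cc(O)c(Br)cc1[C@@H]1c2ccc(OCc3ccccc3)cc2OC[C@H]1c1ccc(OC)c(OCc2ccccc2)c1OC | intermediate
22 | 7-hydroxychroman-4-one | O=C1CCOc2cc(O)ccc21 | starting material
23 | 7-(benzyloxy)chroman-4-one | O=C1CCOc2cc(OCc3ccccc3)ccc21 | intermediate
24 | 7-(benzyloxy)-3-bromochroman-4-one (racemic) | O=C1C(Br)COc2cc(OCc3ccccc3)ccc21 | intermediate
25 | 7-(benzyloxy)-3-bromochroman-4-ol (racemic, cis and trans) | OC1C(Br)COc2cc(OCc3ccccc3)ccc21 | intermediate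
26 | 7-(benzyloxy)-3-bromo-2H-chromene | BrC1=Cc2ccc(OCc3ccccc3)cc2OC1 | intermediate
27 | 2-[7-(benzyloxy)-2H-chromen-3-yl]-4,4,5,5-tetramethyl-1,3,2-dioxaborolane | CC1(C)OB(OC1(C)C)C1=Cc2ccc(OCc3ccccc3)cc2OC1 | intermediate
28 | (3R,4S)-7-(benzyloxy)-4-[4-(benzyloxy)-5-bromo-2-methoxyphenyl]-3-[3-(benzyloxy)-2,4-dimethoxyphenyl]chromane | COc1cc(OCc2ccccc2)c(Br)cc1[C@@H]1c2ccc(OCc3ccccc3)cc2OC[C@H]1c1ccc(OC)c(OCc2ccccc2)c1OC | intermediate
29 | (3R,4S)-7-(benzyloxy)-4-{4-(benzyloxy)-5-[7-(benzyloxy)-2H-chromen-3-yl]-2-methoxyphenyl}-3-[3-(benzyloxy)-2,4-dimethoxyphenyl]chromane | COc1cc(OCc2ccccc2)c(C2=Cc3ccc(OCc4ccccc4)cc3OC2)cc1[C@@H]1c2ccc(OCc3ccccc3)cc2OC[C@H]1c1ccc(OC)c(OCc2ccccc2)c1OC | intermediate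
30 | (3R,4S)-7-(benzyloxy)-4-{4-(benzyloxy)-5-[(3R)-7-(benzyloxy)chroman-3-yl]-2-methoxyphenyl}-3-[3-(benzyloxy)-2,4-dimethoxyphenyl]chromane | COc1cc(OCc2ccccc2)c([C@@H]2COc3cc(OCc4ccccc4)ccc3C2)cc1[C@@H]1c2ccc(OCc3ccccc3)cc2OC[C@H]1c1ccc(OC)c(OCc2ccccc2)c1OC | intermediate
31 | (3R,4S)-4-{4-hydroxy-5-[(3R)-7-hydroxychroman-3-yl]-2-methoxyphenyl}-3-(3-hydroxy-2,4-dimethoxyphenyl)chroman-7-ol | COc1cc(O)c([C@@H]2COc3cc(O)ccc3C2)cc1[C@@H]1c2ccc(O)cc2OC[C@H]1c1ccc(OC)c(O)c1OC | target

## Step count and least certain steps

Total: 23 steps. Longest linear sequence: 14 steps (steps 1 to 5, 10 to 14, 20 to 23).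

**Step 14 (key step).** The likely failures are competing oxidation of the alkoxyarene rings, a second oxidation of the product at C4–H, coupling of the phenoxyl radical, or ring closure too slow to outrun solvent capture of the methide. The fallback sets out from 19 and returns to 21, with oxidation and ring closure separated. DDQ in MeOH/CH2Cl2 at 0 °C oxidises the phenol to the quinone methide, which methanol traps as the benzylic methyl ether F1 (both C4 epimers); this is the known benzylic methoxylation of 4-alkylphenols. BF3·OEt2 in CH2Cl2 at −40 °C then ionises F1, and the known acid-mediated intramolecular Friedel–Crafts alkylation of a para-hydroxybenzyl ether closes the pyran ring to 21. Both epimers converge through the same planar intermediate and the same chair-like transition state.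

**Step 22.** The likely failures are slow hydrogenation or poor facial selectivity, because the olefin carries an ortho-benzyloxy aryl group, and acid-induced migration of the double bond. The fallback sets out from 28 and returns to 31. Palladium-catalysed α-arylation of ketone 23 with 28 (Pd(OAc)2, P(t-Bu)3·HBF4, NaOt-Bu, toluene, 70 °C) gives the isoflavanone F2 as a C3q epimer mixture. Transfer hydrogenation with dynamic kinetic resolution (RuCl(p-cymene)[(R,R)-TsDPEN], HCO2H/Et3N, 40 °C) equilibrates C3q through the enol and reduces one epimer to the cis-(3R,4R)-isoflavan-4-ol F3. Hydrogenolysis (H2, Pd(OH)2/C, EtOAc/EtOH, no added acid) removes the four benzyl groups and the benzylic C4q hydroxyl to give 31. Acid is avoided in the last operation so that C3q is not scrambled by elimination and re-addition.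

**Step 10.** The likely failures are slow alkylation of the stabilised, hindered enolate, loss of the auxiliary through ketene formation on warming, and epimerisation of the α-aryl centre by residual base. The fallback sets out from 5 and 11 and returns to 16. Perkin condensation (Ac2O, Et3N, 100 °C) gives the (E)-2,3-diarylacrylic acid F4. Carboxyl-directed asymmetric hydrogenation with a chiral spiro phosphine–oxazoline iridium catalyst, [Ir(cod)(SIPHOX)]B[3,5-(CF3)2C6H3]4, under H2 with Et3N in MeOH gives the (R)-acid F5, the ligand enantiomer being the one that leads to R. BH3·THF reduces F5 to 16. This path is shorter than steps 5 and 8 to 11, but its enantioselectivity on a doubly ortho-substituted substrate is less assured than auxiliary control.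

**Step 3.** The likely failures are slow oxidative addition and transmetalation at the electron-rich ortho-methoxy bromide, and competing protodebromination. The fallback sets out from 3 and returns to 5. Bromine–lithium exchange (n-BuLi, THF, −78 °C) gives the aryllithium F6, which opens oxirane in the presence of BF3·OEt2 to the 2-arylethanol F7. Oxidation with TEMPO (cat.) and PhI(OAc)2 in MeCN/H2O takes F7 through the aldehyde to acid 5.

## Further compounds

F1 | step 14 | 2-bromo-4-{(2R)-2-[3-(benzyloxy)-2,4-dimethoxyphenyl]-3-[3-(benzyloxy)phenoxy]-1-methoxypropyl}-5-methoxyphenol (both C4 epimers) | COc1cc(O)c(Br)cc1C(OC)[C@@H](COc1cccc(OCc2ccccc2)c1)c1ccc(OC)c(OCc2ccccc2)c1OC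
F2 | step 22 | 7-(benzyloxy)-3-{2-(benzyloxy)-5-[(3R,4S)-7-(benzyloxy)-3-[3-(benzyloxy)-2,4-dimethoxyphenyl]chroman-4-yl]-4-methoxyphenyl}chroman-4-one (C3q epimers) | COc1cc(OCc2ccccc2)c(C2COc3cc(OCc4ccccc4)ccc3C2=O)cc1[C@@H]1c2ccc(OCc3ccccc3)cc2OC[C@H]1c1ccc(OC)c(OCc2ccccc2)c1OC
F3 | step 22 | (3R,4R)-7-(benzyloxy)-3-{2-(benzyloxy)-5-[(3R,4S)-7-(benzyloxy)-3-[3-(benzyloxy)-2,4-dimethoxyphenyl]chroman-4-yl]-4-methoxyphenyl}chroman-4-ol (cis) | COc1cc(OCc2ccccc2)c([C@@H]2COc3cc(OCc4ccccc4)ccc3[C@@H]2O)cc1[C@@H]1c2ccc(OCc3ccccc3)cc2OC[C@H]1c1ccc(OC)c(OCc2ccccc2)c1OC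
F4 | step 10 | (E)-2-[3-(benzyloxy)-2,4-dimethoxyphenyl]-3-{5-bromo-2-methoxy-4-[(4-methylbenzenesulfonyl)oxy]phenyl}prop-2-enoic acid | OC(=O)/C(=C/c1cc(Br)c(OS(=O)(=O)c2ccc(C)cc2)cc1OC)c1ccc(OC)c(OCc2ccccc2)c1OC
F5 | step 10 | (2R)-2-[3-(benzyloxy)-2,4-dimethoxyphenyl]-3-{5-bromo-2-methoxy-4-[(4-methylbenzenesulfonyl)oxy]phenyl}propanoic acid | OC(=O)[C@H](Cc1cc(Br)c(OS(=O)(=O)c2ccc(C)cc2)cc1OC)c1ccc(OC)c(OCc2ccccc2)c1OC
F6 | step 3 | [3-(benzyloxy)-2,4-dimethoxyphenyl]lithium | [Li]c1ccc(OC)c(OCc2ccccc2)c1OC
F7 | step 3 | 2-[3-(benzyloxy)-2,4-dimethoxyphenyl]ethan-1-ol | OCCc1ccc(OC)c(OCc2ccccc2)c1OC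
A1 | alternative 1 | secondary pinacol boronate with ring A and ring E on C4 and ring B and boron on C3, configured as C4 and C3 of 31, with (3R)-chroman Q | COc1cc(OCc2ccccc2)c([C@@H]2COc3cc(OCc4ccccc4)ccc3C2)cc1[C@H](c1ccc(OCc2ccccc2)cc1OCOC)[C@@H](B1OC(C)(C)C(C)(C)O1)c1ccc(OC)c(OCc2ccccc2)c1OC
A2 | alternative 1 | (E)-alkenyl pinacol boronate of ring E bearing (3R)-7-(benzyloxy)chroman-3-yl at C1' | COc1cc(OCc2ccccc2)c([C@@H]2COc3cc(OCc4ccccc4)ccc3C2)cc1/C=C/B1OC(C)(C)C(C)(C)O1
A3 | alternative 1 | [3-(benzyloxy)-2,4-dimethoxyphenyl]lithium | [Li]c1ccc(OC)c(OCc2ccccc2)c1OC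
A4 | alternative 1 | 4-(benzyloxy)-2-(methoxymethoxy)phenyl trifluoromethanesulfonate | COCOc1cc(OCc2ccccc2)ccc1OS(=O)(=O)C(F)(F)F
A5 | alternative 2 | cis-3-(benzyloxy)-9-methoxypterocarpan-8-ol, C6a configured as C3q of 31 | COc1cc4c([C@@H]2COc3cc(OCc5ccccc5)ccc3[C@@H]2O4)cc1O
A6 | alternative 2 | 7-(benzyloxy)-2H-chromene | C1=Cc2ccc(OCc3ccccc3)cc2OC1
A7 | alternative 2 | 2-methoxy-1,4-benzoquinone | COC1=CC(=O)C=CC1=O
A8 | alternative 3 | [4-(benzyloxy)-2-(methoxymethoxy)phenyl]{5-[(3R)-7-(benzyloxy)chroman-3-yl]-4-hydroxy-2-methoxyphenyl}methanone | COc1cc(O)c([C@@H]2COc3cc(OCc4ccccc4)ccc3C2)cc1C(=O)c1ccc(OCc2ccccc2)cc1OCOC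
A9 | alternative 3 | (Z)-1,1-dimethoxy-3-(trimethylsilyloxy)buta-1,3-diene bearing (3R)-7-(benzyloxy)chroman-3-yl at C4 | COC(OC)=C/C(O[Si](C)(C)C)=C/[C@@H]1COc2cc(OCc3ccccc3)ccc2C1
A10 | alternative 3 | 1-[4-(benzyloxy)-2-(methoxymethoxy)phenyl]prop-2-yn-1-one | C#CC(=O)c1ccc(OCc2ccccc2)cc1OCOC
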